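**Strategy.** Everything rests on closing the six-membered carbocycle at C3–C4 (ring numbering of 7-oxabicyclo[4.1.0]heptan-2-one) by an intramolecular carbonyl-ene reaction. The key step exploits the homoallylic alcohol array O–C3–C4–C(=CH2), trans on the ring and flanked by the C2 ketone. In one operation a chelated epoxy glyoxal should form the ring, the C3 hydroxyl, both stereocentres C3 and C4 and the exocyclic methylene. The precursor is an acyclic cis-epoxy α-keto aldehyde carrying a (Z)-trisubstituted allylic silyl ether. It comes from a symmetric (2Z,5Z)-dienediol made by a two-directional Wittig reaction, then differentiated by monosilylation and asymmetric epoxidation. The prenyl carbinol side chain and the two esters follow.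

Key step: step 7

Remark: ring atoms are numbered as in 7-oxabicyclo[4.1.0]heptan-2-one (C1 methyl-bearing epoxide carbon, C2 ketone, C3 oxygen-bearing carbon, C4 side-chain carbon, C6 epoxide CH); the side-chain carbinol carbon is called C3′. Reagent enantiomers (tartrate, bis(oxazoline), BINOL) are assigned by analogy with the literature cases cited in each step, and each assignment is to be confirmed on the first run; t-Bu-box = 2,2′-(propane-2,2-diyl)bis[(4S)-4-tert-butyl-4,5-dihydro-1,3-oxazole].

**Step 1**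
Reactants: 1 propane-1,3-diylbis(triphenylphosphonium) dibromide; 2 1-[(tert-butyldimethylsilyl)oxy]propan-2-one (2 equiv)
Product: 4 (2Z,5Z)-1,7-bis[(tert-butyldimethylsilyl)oxy]-2,6-dimethylhepta-2,5-diene, via bis-ylide 3 (not isolated)
Conditions: KHMDS (2.05 equiv), THF, −78 → 0 °C; then 2, −78 °C → rt
Reagents that add atoms: none
Why: Two-directional Wittig olefination; unstabilised ylides add to α-silyloxy ketones with high (Z) selectivity (ylide chain cis to the CH2OSi group), so both trisubstituted alkenes should form as (Z).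

**Step 2**
Reactants: 4
Product: 5 (2Z,5Z)-2,6-dimethylhepta-2,5-diene-1,7-diol
Conditions: TBAF, THF, 0 °C → rt
Reagents that add atoms: none
Why: Fluoride-mediated desilylation should free both allylic alcohols without touching the skipped (Z,Z)-diene.

**Step 3**
Reactants: 5
Product: 7 (2Z,5Z)-7-[(tert-butyldimethylsilyl)oxy]-2,6-dimethylhepta-2,5-dien-1-ol, via monosodium alkoxide 6 (not isolated)
Conditions: NaH (1.0 equiv), THF, 0 °C → rt; then TBSCl (1.0 equiv)
Reagents that add atoms: tert-butyldimethylsilyl chloride, CC(C)(C)[Si](C)(C)Cl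
Why: Monosilylation of a symmetric diol through its sparingly soluble monosodium alkoxide should differentiate the two identical termini; no stereocentre is formed.

**Step 4**
Reactants: 7
Product: 8 [(2R,3S)-3-{(2Z)-4-[(tert-butyldimethylsilyl)oxy]-3-methylbut-2-en-1-yl}-2-methyloxiran-2-yl]methanol
Conditions: Ti(OiPr)4 (10 mol%), D-(−)-diethyl tartrate (12 mol%), t-BuOOH, 4 Å MS, CH2Cl2, −20 °C
Reagents that add atoms: tert-butyl hydroperoxide, CC(C)(C)OO
Why: Sharpless asymmetric epoxidation acts only on the free (Z)-allylic alcohol; the D-(−)-tartrate catalyst should give the (2R,3S)-epoxy alcohol (mirror-image sense of the L-(+)-tartrate epoxidation of nerol to its (2S,3R)-epoxide), and the (Z) geometry fixes the cis relation of the two carbon arms that later become ring bonds.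

**Step 5**
Reactants: 8
Product: 9 (2S,3S)-3-{(2Z)-4-[(tert-butyldimethylsilyl)oxy]-3-methylbut-2-en-1-yl}-2-methyloxirane-2-carboxylic acid
Conditions: TEMPO (20 mol%), PhI(OAc)2 (2.2 equiv), MeCN/H2O 1:1, 0 °C → rt; used at once
Reagents that add atoms: water, O
Why: Oxoammonium-mediated oxidation of the primary alcohol through the aldehyde hydrate should give the acid while leaving alkene, epoxide, silyl ether and both stereocentres untouched.

**Step 6**
Reactants: 9
Product: 11 2-diazo-1-[(2S,3S)-3-{(2Z)-4-[(tert-butyldimethylsilyl)oxy]-3-methylbut-2-en-1-yl}-2-methyloxiran-2-yl]ethan-1-one, via mixed carbonic anhydride 10 (not isolated)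
Conditions: i-BuOCOCl, N-methylmorpholine, THF, −20 °C; then CH2N2, Et2O, −20 → 0 °C
Reagents that add atoms: diazomethane, C=[N+]=[N-]; isobutyl chloroformate, CC(C)COC(=O)Cl (its atoms remain only in intermediate 10)
Why: Acylation of diazomethane by the mixed anhydride (first stage of an Arndt–Eistert sequence) should give the α-diazoketone under acid-free conditions that the glycidic epoxide tolerates.

**Step 7**
Reactants: 11
Product: 13 (1S,3S,4S,6S)-4-{3-[(tert-butyldimethylsilyl)oxy]prop-1-en-2-yl}-3-hydroxy-1-methyl-7-oxabicyclo[4.1.0]heptan-2-one, via epoxy glyoxal 12 (not isolated)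
Conditions: DMDO (1.0 equiv), acetone, −78 °C; concentration at 0 °C; then [Cu((S,S)-t-Bu-box)](SbF6)2 (10 mol%), 4 Å MS, CH2Cl2, −40 → 0 °C
Reagents that add atoms: dimethyldioxirane, CC1(C)OO1
Why: Dimethyldioxirane turns the diazo carbon into the anhydrous aldehyde of glyoxal 12 with loss of N2; the divalent-copper bis(oxazoline) complex then chelates the two adjacent carbonyl oxygens and triggers a concerted, asynchronous type-one intramolecular carbonyl-ene reaction in which the alkene carbon that becomes C4 attacks the aldehyde carbon (C3), a hydrogen of the vinylic methyl group passes to the aldehyde oxygen and the double bond moves to the exocyclic C=CH2 position. The closest known reactions are the Lewis-acid cyclisation of citronellal to isopulegol and the copper–bis(oxazoline)-catalysed glyoxylate-ene reaction. The six-membered carbocycle closes in a 6-exo-trig mode with respect to the aldehyde, with the carbonyl oxygen and the donor alkene both remaining outside the new ring. C3 is controlled by the catalyst, whose (S,S)-tert-butyl ligand should leave the Si face of the chelated aldehyde open as in glyoxylate-ene reactions, and C4 follows from the chair-like transition state with the chelated C3–O bond and the alkene both pseudo-equatorial, which gives the trans C3/C4 relation and so places the side chain cis to the epoxide oxygen. The step needs hydrogen transfer from CH3 and not from CH2OSi, secured by the (Z) geometry (CH3 syn to the vinylic hydrogen) and the deactivated α-silyloxy C–H bonds, and reaction of the aldehyde rather than the ketone, secured by its higher electrophilicity and the six-membered ring size; whether catalyst and epoxide configuration are matched is the open point.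

**Step 8**
Reactants: 13
Product: 14 (1S,3S,4S,6S)-4-{3-[(tert-butyldimethylsilyl)oxy]prop-1-en-2-yl}-1-methyl-2-oxo-7-oxabicyclo[4.1.0]heptan-3-yl 3-methylbut-2-enoate
Conditions: 3-methylbut-2-enoyl chloride, pyridine, DMAP (cat.), CH2Cl2, 0 °C
Reagents that add atoms: 3-methylbut-2-enoyl chloride, CC(C)=CC(=O)Cl
Why: O-acylation of the secondary α-ketol with the acid chloride under pyridine (a weak base that avoids deconjugation of the senecioyl unit) should install the senecioate; C3 is not touched and would in any case rest in the trans-diequatorial arrangement.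

**Step 9**
Reactants: 14
Product: 15 (1S,3S,4S,6S)-4-(3-hydroxyprop-1-en-2-yl)-1-methyl-2-oxo-7-oxabicyclo[4.1.0]heptan-3-yl 3-methylbut-2-enoate
Conditions: HF·pyridine, pyridine, THF, 0 °C → rt
Reagents that add atoms: none
Why: Buffered fluoride cleavage of the primary allylic silyl ether should leave the α-acyloxy ketone, the epoxide and the ester intact.

**Step 10**
Reactants: 15
Product: 16 (1S,3S,4S,6S)-1-methyl-2-oxo-4-(3-oxoprop-1-en-2-yl)-7-oxabicyclo[4.1.0]heptan-3-yl 3-methylbut-2-enoate
Conditions: Dess–Martin periodinane, CH2Cl2, 0 °C → rt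
Reagents that add atoms: none
Why: Base-free hypervalent-iodine oxidation of the primary allylic alcohol should give the α-substituted acrolein without moving the exocyclic alkene or epimerising C4.

**Step 11**
Reactants: 16
Product: 17 (1S,3S,4S,6S)-4-[(3S)-3-hydroxyhexa-1,5-dien-2-yl]-1-methyl-2-oxo-7-oxabicyclo[4.1.0]heptan-3-yl 3-methylbut-2-enoate
Conditions: allyltributylstannane, (S)-BINOL (20 mol%), Ti(OiPr)4 (10 mol%), 4 Å MS, CH2Cl2, −20 °C; aq. NaHCO3 work-up
Reagents that add atoms: allyltributylstannane, C=CC[Sn](CCCC)(CCCC)CCCC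
Why: Keck asymmetric allylation; the BINOL–titanium Lewis acid activates only the aldehyde (hindered ketone and esters do not react with the allylstannane), and the (S)-BINOL catalyst should direct allyl to the Si face, giving the (S) carbinol C3′ by reagent control.

**Step 12**
Reactants: 17
Product: 18 (1S,3S,4S,6S)-4-[(3S)-3-hydroxy-6-methylhepta-1,5-dien-2-yl]-1-methyl-2-oxo-7-oxabicyclo[4.1.0]heptan-3-yl 3-methylbut-2-enoate
Conditions: second-generation Hoveyda–Grubbs catalyst RuCl2(H2IMes)(=CH–C6H4-2-OiPr) (5 mol%), 2-methylbut-2-ene/CH2Cl2, 40 °C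
Reagents that add atoms: 2-methylbut-2-ene, CC=C(C)C
Why: Olefin cross-metathesis of the only monosubstituted alkene with excess 2-methylbut-2-ene should turn the allyl into the prenyl terminus; the 1,1-disubstituted alkene and the trisubstituted enoate are too hindered or electron-poor to take part.

**Step 13**
Reactants: 18
Product: 19 (3S)-6-methyl-2-[(1S,3S,4S,6S)-1-methyl-3-[(3-methylbut-2-enoyl)oxy]-2-oxo-7-oxabicyclo[4.1.0]heptan-4-yl]hepta-1,5-dien-3-yl (2Z)-2-methylbut-2-enoate
Conditions: angelic acid, 2,4,6-trichlorobenzoyl chloride, Et3N, toluene, rt; then 18, toluene, 80 °C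
Reagents that add atoms: angelic acid [(2Z)-2-methylbut-2-enoic acid], C/C=C(/C)C(=O)O
Why: Yamaguchi-type esterification through the preformed mixed anhydride without DMAP should acylate the hindered allylic alcohol with retention at C3′ and without (Z)→(E) isomerisation of the angelate.

**Compound list**
1 | propane-1,3-diylbis(triphenylphosphonium) dibromide | [Br-].[Br-].C(C[P+](c1ccccc1)(c1ccccc1)c1ccccc1)C[P+](c1ccccc1)(c1ccccc1)c1ccccc1 | starting material
2 | 1-[(tert-butyldimethylsilyl)oxy]propan-2-one | CC(=O)CO[Si](C)(C)C(C)(C)C | starting material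
3 | bis-ylide, (propane-1,3-diylidene)bis(triphenyl-λ5-phosphane) | C(C=P(c1ccccc1)(c1ccccc1)c1ccccc1)C=P(c1ccccc1)(c1ccccc1)c1ccccc1 | intermediate (not isolated)
4 | (2Z,5Z)-1,7-bis[(tert-butyldimethylsilyl)oxy]-2,6-dimethylhepta-2,5-diene | CC(C)(C)[Si](C)(C)OC/C(C)=C\C/C=C(C)\CO[Si](C)(C)C(C)(C)C | intermediate
5 | (2Z,5Z)-2,6-dimethylhepta-2,5-diene-1,7-diol | OC/C(C)=C\C/C=C(C)\CO | intermediate
6 | monosodium alkoxide of diol 5 | [Na+].[O-]C/C(C)=C\C/C=C(C)\CO | intermediate (not isolated)
7 | (2Z,5Z)-7-[(tert-butyldimethylsilyl)oxy]-2,6-dimethylhepta-2,5-dien-1-ol | OC/C(C)=C\C/C=C(C)\CO[Si](C)(C)C(C)(C)C | intermediate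
8 | [(2R,3S)-3-{(2Z)-4-[(tert-butyldimethylsilyl)oxy]-3-methylbut-2-en-1-yl}-2-methyloxiran-2-yl]methanol | OC[C@@]1(C)O[C@H]1C/C=C(C)\CO[Si](C)(C)C(C)(C)C | intermediate
9 | (2S,3S)-3-{(2Z)-4-[(tert-butyldimethylsilyl)oxy]-3-methylbut-2-en-1-yl}-2-methyloxirane-2-carboxylic acid | OC(=O)[C@@]1(C)O[C@H]1C/C=C(C)\CO[Si](C)(C)C(C)(C)C | intermediate
10 | mixed anhydride of acid 9 with isobutyl hydrogen carbonate | CC(C)COC(=O)OC(=O)[C@@]1(C)O[C@H]1C/C=C(C)\CO[Si](C)(C)C(C)(C)C | intermediate (not isolated)
11 | 2-diazo-1-[(2S,3S)-3-{(2Z)-4-[(tert-butyldimethylsilyl)oxy]-3-methylbut-2-en-1-yl}-2-methyloxiran-2-yl]ethan-1-one | [N-]=[N+]=CC(=O)[C@@]1(C)O[C@H]1C/C=C(C)\CO[Si](C)(C)C(C)(C)C | intermediate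
12 | 2-[(2S,3S)-3-{(2Z)-4-[(tert-butyldimethylsilyl)oxy]-3-methylbut-2-en-1-yl}-2-methyloxiran-2-yl]-2-oxoacetaldehyde | O=CC(=O)[C@@]1(C)O[C@H]1C/C=C(C)\CO[Si](C)(C)C(C)(C)C | intermediate (not isolated)
13 | (1S,3S,4S,6S)-4-{3-[(tert-butyldimethylsilyl)oxy]prop-1-en-2-yl}-3-hydroxy-1-methyl-7-oxabicyclo[4.1.0]heptan-2-one | C=C(CO[Si](C)(C)C(C)(C)C)[C@@H]1C[C@@H]2O[C@]2(C)C(=O)[C@H]1O | intermediate
14 | (1S,3S,4S,6S)-4-{3-[(tert-butyldimethylsilyl)oxy]prop-1-en-2-yl}-1-methyl-2-oxo-7-oxabicyclo[4.1.0]heptan-3-yl 3-methylbut-2-enoate | C=C(CO[Si](C)(C)C(C)(C)C)[C@@H]1C[C@@H]2O[C@]2(C)C(=O)[C@H]1OC(=O)C=C(C)C | intermediate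
15 | (1S,3S,4S,6S)-4-(3-hydroxyprop-1-en-2-yl)-1-methyl-2-oxo-7-oxabicyclo[4.1.0]heptan-3-yl 3-methylbut-2-enoate | C=C(CO)[C@@H]1C[C@@H]2O[C@]2(C)C(=O)[C@H]1OC(=O)C=C(C)C | intermediate
16 | (1S,3S,4S,6S)-1-methyl-2-oxo-4-(3-oxoprop-1-en-2-yl)-7-oxabicyclo[4.1.0]heptan-3-yl 3-methylbut-2-enoate | C=C(C=O)[C@@H]1C[C@@H]2O[C@]2(C)C(=O)[C@H]1OC(=O)C=C(C)C | intermediate
17 | (1S,3S,4S,6S)-4-[(3S)-3-hydroxyhexa-1,5-dien-2-yl]-1-methyl-2-oxo-7-oxabicyclo[4.1.0]heptan-3-yl 3-methylbut-2-enoate | C=C([C@H](CC=C)O)[C@@H]1C[C@@H]2O[C@]2(C)C(=O)[C@H]1OC(=O)C=C(C)C | intermediate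
18 | (1S,3S,4S,6S)-4-[(3S)-3-hydroxy-6-methylhepta-1,5-dien-2-yl]-1-methyl-2-oxo-7-oxabicyclo[4.1.0]heptan-3-yl 3-methylbut-2-enoate | C=C([C@H](CC=C(C)C)O)[C@@H]1C[C@@H]2O[C@]2(C)C(=O)[C@H]1OC(=O)C=C(C)C | intermediate
19 | (3S)-6-methyl-2-[(1S,3S,4S,6S)-1-methyl-3-[(3-methylbut-2-enoyl)oxy]-2-oxo-7-oxabicyclo[4.1.0]heptan-4-yl]hepta-1,5-dien-3-yl (2Z)-2-methylbut-2-enoate | C=C([C@H](CC=C(C)C)OC(=O)/C(C)=C\C)[C@@H]1C[C@@H]2O[C@]2(C)C(=O)[C@H]1OC(=O)C=C(C)C | target

**Totals**
Total step count: 13. Longest linear sequence: 13 steps (fully linear from 1 and 2).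

**Steps most likely to fail**

Step 7. What may go wrong: competing epoxidation of the trisubstituted alkene by the dioxirane, Lewis-acid opening of the epoxy ketone, or poor facial selectivity at the aldehyde if catalyst and epoxide configuration are mismatched. The fallback gives up the glyoxal and closes the ring with C2 at the alcohol oxidation level under a simple aluminium Lewis acid; it sets out from 8 and comes back at 14. Dess–Martin oxidation of 8 would give the epoxy aldehyde (2S,3S)-3-{(2Z)-4-[(tert-butyldimethylsilyl)oxy]-3-methylbut-2-en-1-yl}-2-methyloxirane-2-carbaldehyde F1. Addition of Et3SiCN (cat. Et3N, CH2Cl2, 0 °C) would give the O-triethylsilyl cyanohydrin F2 as both epimers at the new carbon. DIBAL-H (toluene, −78 °C) and mild hydrolysis would give the α-triethylsilyloxy aldehyde F3. Me2AlCl (CH2Cl2, −78 °C) should then effect the type-one carbonyl-ene closure of the same C3–C4 bond to the cyclohexanol F4. Acylation with 3-methylbut-2-enoyl chloride and pyridine would give the senecioate F5, and PPTS in MeOH at 0 °C should remove only the secondary triethylsilyl ether to give the C2 alcohol F6. Dess–Martin oxidation of F6 returns ketone 14.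

Step 1. What may go wrong: erosion of (Z) selectivity in one of the two olefinations, or incomplete second olefination of the bis-ylide with the ketone. The fallback builds the two alkenes one after the other by two different (Z)-selective olefinations; it sets out from 2 and comes back at 7, which also bypasses steps 2 and 3. Wittig reaction of 2 with the ylide from [2-(1,3-dioxolan-2-yl)ethyl]triphenylphosphonium bromide (KHMDS, THF, −78 °C) would give the (Z)-alkenyl dioxolane F7. Acetal cleavage with CeCl3·7H2O and NaI (cat.) in MeCN would give the β,γ-unsaturated aldehyde (3Z)-5-[(tert-butyldimethylsilyl)oxy]-4-methylpent-3-enal F8, to be used at once. Still–Gennari olefination (methyl 2-[bis(2,2,2-trifluoroethoxy)phosphoryl]propanoate, KHMDS, 18-crown-6, THF, −78 °C) would give the (2Z,5Z)-dienoate F9. DIBAL-H reduction of F9 gives 7.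

Step 11. What may go wrong: slow addition to the hindered α-branched enal, or insufficient reagent control at the new carbinol centre next to the existing ring stereocentres. The fallback replaces catalytic Lewis-acid activation by a stoichiometric chiral allylborane that reacts through a closed six-membered transition state; it sets out from 16 and comes back at 17. The reagent would be (−)-B-allyldiisopinocampheylborane (the enantiomer that converts benzaldehyde into (S)-1-phenylbut-3-en-1-ol), Et2O, −78 °C, with a non-oxidative ethanolamine work-up to spare the esters and the epoxy ketone. No new isolated compound arises.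

**Further compounds**
F1 | step 7 | (2S,3S)-3-{(2Z)-4-[(tert-butyldimethylsilyl)oxy]-3-methylbut-2-en-1-yl}-2-methyloxirane-2-carbaldehyde | O=C[C@@]1(C)O[C@H]1C/C=C(C)\CO[Si](C)(C)C(C)(C)C
F2 | step 7 | 2-[(2S,3S)-3-{(2Z)-4-[(tert-butyldimethylsilyl)oxy]-3-methylbut-2-en-1-yl}-2-methyloxiran-2-yl]-2-[(triethylsilyl)oxy]acetonitrile (both epimers at the cyanohydrin carbon) | N#CC(O[Si](CC)(CC)CC)[C@@]1(C)O[C@H]1C/C=C(C)\CO[Si](C)(C)C(C)(C)C
F3 | step 7 | 2-[(2S,3S)-3-{(2Z)-4-[(tert-butyldimethylsilyl)oxy]-3-methylbut-2-en-1-yl}-2-methyloxiran-2-yl]-2-[(triethylsilyl)oxy]acetaldehyde (both epimers at the silyloxy carbon) | O=CC(O[Si](CC)(CC)CC)[C@@]1(C)O[C@H]1C/C=C(C)\CO[Si](C)(C)C(C)(C)C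
F4 | step 7 | 4-{3-[(tert-butyldimethylsilyl)oxy]prop-1-en-2-yl}-1-methyl-2-[(triethylsilyl)oxy]-7-oxabicyclo[4.1.0]heptan-3-ol, configured as 13 at C1, C3, C4 and C6, both epimers at C2 | C=C(CO[Si](C)(C)C(C)(C)C)[C@@H]1C[C@@H]2O[C@]2(C)C(O[Si](CC)(CC)CC)[C@H]1O
F5 | step 7 | 4-{3-[(tert-butyldimethylsilyl)oxy]prop-1-en-2-yl}-1-methyl-2-[(triethylsilyl)oxy]-7-oxabicyclo[4.1.0]heptan-3-yl 3-methylbut-2-enoate, configured as 13 at C1, C3, C4 and C6, both epimers at C2 | C=C(CO[Si](C)(C)C(C)(C)C)[C@@H]1C[C@@H]2O[C@]2(C)C(O[Si](CC)(CC)CC)[C@H]1OC(=O)C=C(C)C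
F6 | step 7 | 4-{3-[(tert-butyldimethylsilyl)oxy]prop-1-en-2-yl}-2-hydroxy-1-methyl-7-oxabicyclo[4.1.0]heptan-3-yl 3-methylbut-2-enoate, configured as 13 at C1, C3, C4 and C6, both epimers at C2 | C=C(CO[Si](C)(C)C(C)(C)C)[C@@H]1C[C@@H]2O[C@]2(C)C(O)[C@H]1OC(=O)C=C(C)C
F7 | step 1 | 2-{(2Z)-4-[(tert-butyldimethylsilyl)oxy]-3-methylbut-2-en-1-yl}-1,3-dioxolane | CC(C)(C)[Si](C)(C)OC/C(C)=C\CC1OCCO1
F8 | step 1 | (3Z)-5-[(tert-butyldimethylsilyl)oxy]-4-methylpent-3-enal | CC(C)(C)[Si](C)(C)OC/C(C)=C\CC=O
F9 | step 1 | methyl (2Z,5Z)-7-[(tert-butyldimethylsilyl)oxy]-2,6-dimethylhepta-2,5-dienoate | COC(=O)/C(C)=C\C/C=C(C)\CO[Si](C)(C)C(C)(C)C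
F0 | step 11 | none | none
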